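**Retrosynthetic overview**
1. Ring D and the C11=C12 alkene are made last: a quinone carrying a free C5–OH and a C12 pivalate closes by intramolecular oxa-Michael addition at C6 with loss of pivalate.
2. The quinone (ring C) comes from a 2,5-dimethoxyarene; the C5 carbinol comes from a 1,2-diketone by ketoreductase reduction.
3. Ring B comes from Friedel–Crafts opening of a tertiary epoxide by the arene (Sharpless epoxidation, then inversion at C19).
4. Ring A comes first, from a Rh/BINAP conjugate addition–aldol cyclisation of an alkenylboronate onto an aryl enone–methyl ketone (sets C14, C13, C17).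
5. Order of ring formation: A, B, C (unmasked as quinone), D.

Locants follow the target SMILES left to right: C1–C3 (CH3)2C=, C4 =CH, C5 O–CH, C6 spiro C–O, C7 C=O, C8=C9, C10 C=O, C11=C12, C13/C14 ring-fusion CH, C15/C16 CH2, C17 C(OH) with C18H3, C19 quaternary C with C20H3, C21 C=O. Rings: A = C13–C17, B = C6/C11–C14/C19, C = C6–C11, D = furanone.

Assumption: the sense of induction in step 6 follows the Hayashi–Miyaura model for (R)-BINAP; if the opposite sense is found, (S)-BINAP is used and nothing else changes.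

Assumption: C12 is drawn as S (chelation model); its configuration is immaterial because C12 becomes sp2 in step 19.

**Step 1**
Reactants: 1 2,5-dimethoxybenzoyl chloride
Product: 2 N,2,5-trimethoxy-N-methylbenzamide
Conditions: MeNHOMe·HCl, Et3N, CH2Cl2, 0 °C → rt
Reagents that add atoms: N,O-dimethylhydroxylamine hydrochloride, CNOC.Cl
Why: N-acylation of the amine by the acid chloride gives the Weinreb amide, which later stops organometallic addition at the ketone stage; no stereocentre.

**Step 2**
Reactants: 2 N,2,5-trimethoxy-N-methylbenzamide; 3 vinylmagnesium bromide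
Product: 4 1-(2,5-dimethoxyphenyl)prop-2-en-1-one
Conditions: THF, −10 °C; inverse quench into cold 1 M HCl
Reagents that add atoms: none
Why: Weinreb ketone synthesis; the chelated adduct collapses only on acidic quench, and the inverse acidic quench keeps the liberated amine from adding back to the enone.

**Step 3**
Reactants: 4 1-(2,5-dimethoxyphenyl)prop-2-en-1-one; 5 hex-5-en-2-one
Product: 6 (E)-1-(2,5-dimethoxyphenyl)hept-2-ene-1,6-dione
Conditions: RuCl2(H2IMes)(=CH-C6H4-2-OiPr) (second-generation Hoveyda–Grubbs catalyst, 3 mol %), 5 (3 equiv), CH2Cl2, 40 °C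
Reagents that add atoms: none
Why: olefin cross-metathesis of an electron-poor enone and an unhindered terminal alkene is selective for the E cross-product.

**Step 4**
Reactants: 7 but-2-yn-1-ol
Product: 8 (but-2-yn-1-yloxy)(tert-butyl)dimethylsilane
Conditions: TBSCl, imidazole, CH2Cl2, 0 °C → rt
Reagents that add atoms: tert-butyldimethylsilyl chloride, CC(C)(C)[Si](C)(C)Cl
Why: standard silyl ether formation on a primary alcohol.

**Step 5**
Reactants: 8 (but-2-yn-1-yloxy)(tert-butyl)dimethylsilane
Product: 9 (Z)-tert-butyldimethyl{[3-(4,4,5,5-tetramethyl-1,3,2-dioxaborolan-2-yl)but-2-en-1-yl]oxy}silane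
Conditions: CuCl (5 mol %), PCy3 (6 mol %), NaOtBu (10 mol %), B2pin2 (1.1 equiv), MeOH (2 equiv), toluene, rt
Reagents that add atoms: bis(pinacolato)diboron, CC1(C)OB(OC1(C)C)B1OC(C)(C)C(C)(C)O1
Why: copper-catalysed borylcupration–protonation (formal hydroboration) adds H and B syn, with boron on the methyl-bearing alkyne carbon remote from the propargylic oxygen, so CH3 and CH2OTBS end up cis.

**Step 6**
Reactants: 6 (E)-1-(2,5-dimethoxyphenyl)hept-2-ene-1,6-dione; 9 (Z)-alkenylboronate
Product: 11 (13R,14S,17S)-ring A ketol (2,5-dimethoxybenzoyl at C13; C17(OH)CH3 cis to it; (E)-4-(TBSO)but-2-en-2-yl at C14 trans to it), via rhodium Z-enolate 10 (not isolated)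
Conditions: [Rh(cod)Cl]2 (2.5 mol %), (R)-BINAP (6 mol %), KOH (aq), 9 (2 equiv), dioxane/H2O 10:1, 95 °C
Reagents that add atoms: none
Why: Hayashi–Miyaura asymmetric conjugate addition sets C14 under ligand control, and the enolate is trapped by the tethered methyl ketone in a closed Zimmerman–Traxler aldol cyclisation that puts the C17 hydroxyl cis to the C13 aroyl group and the aroyl group trans to the C14 substituent.

**Step 7**
Reactants: 11 ring A ketol
Product: 12 (12S,13S,14S,17S)-1,3-diol (C12 benzylic carbinol)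
Conditions: Et2BOMe, NaBH4, THF/MeOH 4:1, −78 °C; MeOH co-evaporation
Reagents that add atoms: none
Why: Narasaka–Prasad chelation-controlled reduction of the β-hydroxy ketone delivers hydride to the exposed face of the carbonyl; the new C12 centre is later destroyed.

**Step 8**
Reactants: 12 1,3-diol
Product: 13 C12 pivalate (C17 tertiary OH free)
Conditions: PivCl, pyridine, DMAP (cat.), CH2Cl2, 0 → 40 °C
Reagents that add atoms: pivaloyl chloride, CC(C)(C)C(Cl)=O
Why: DMAP-catalysed acylation esterifies the secondary benzylic alcohol and not the tertiary one; the pivalate is both a robust protecting group and the later leaving group.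

**Step 9**
Reactants: 13 C12 pivalate
Product: 14 (E)-allylic alcohol (C5H2OH)
Conditions: HF·pyridine, pyridine, THF, 0 °C → rt
Reagents that add atoms: none
Why: buffered fluoride desilylation cleaves the primary silyl ether and leaves the pivalate and the tertiary alcohol alone.

**Step 10**
Reactants: 14 (E)-allylic alcohol
Product: 15 (19R,21R)-2,3-epoxy alcohol
Conditions: Ti(OiPr)4 (10 mol %), D-(−)-diethyl tartrate (12 mol %), t-BuOOH, 4 Å MS, CH2Cl2, −20 °C
Reagents that add atoms: tert-butyl hydroperoxide, CC(C)(C)OO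
Why: Sharpless asymmetric epoxidation; with D-(−)-tartrate the geraniol-type (E)-allylic alcohol is epoxidised on the face that gives the (19R,21R)-epoxide under reagent control.

**Step 11**
Reactants: 15 epoxy alcohol
Product: 16 (19R,21S)-epoxy aldehyde (C5 = CHO)
Conditions: Dess–Martin periodinane, NaHCO3, CH2Cl2, 0 °C → rt
Reagents that add atoms: none
Why: Dess–Martin oxidation is mild enough to leave the epoxide, the pivalate and the tertiary alcohol untouched.

**Step 12**
Reactants: 16 epoxy aldehyde; 17 (2-methylprop-1-en-1-yl)magnesium bromide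
Product: 18 epoxy allylic alcohol (C5 epimer mixture)
Conditions: 17 (3 equiv), THF, −78 °C; aq NH4Cl
Reagents that add atoms: none
Why: Grignard 1,2-addition to the aldehyde at −78 °C is far faster than attack on the hindered pivalate or the epoxide; the C5 epimer mixture is erased in step 16.

**Step 13**
Reactants: 18 epoxy allylic alcohol
Product: 19 C5 tert-butyldimethylsilyl ether (C5 epimer mixture)
Conditions: TBSCl, imidazole, DMAP (cat.), DMF, rt
Reagents that add atoms: tert-butyldimethylsilyl chloride, CC(C)(C)[Si](C)(C)Cl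
Why: silyl ether formation on the secondary alcohol only; it removes a competing oxygen nucleophile before the Lewis-acid step.

**Step 14**
Reactants: 19 epoxy silyl ether
Product: 20 tricyclic C21 alcohol (rings A and B plus dimethoxyarene; 12S,13S,14S,17S,19R,21S; C5 epimers)
Conditions: BF3·OEt2, CH2Cl2, −78 °C; aq NaHCO3
Reagents that add atoms: none
Why: intramolecular Friedel–Crafts epoxide–arene cyclisation (6-exo); arene carbon C6, activated by its ortho methoxy group, opens the epoxide at tertiary C19 anti to the leaving oxygen, so C19 is set by inversion and ring B closes trans-fused.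

**Step 15**
Reactants: 20 tricyclic alcohol
Product: 21 C5,C21-diol (C5 epimer mixture)
Conditions: HF·pyridine, pyridine, THF, 0 °C → rt
Reagents that add atoms: none
Why: fluoride desilylation of the secondary silyl ether under buffered conditions that spare the benzylic pivalate.

**Step 16**
Reactants: 21 diol
Product: 22 (12S,13S,14S,17S,19R)-C5,C21-diketone
Conditions: (COCl)2, DMSO, CH2Cl2, −78 °C; Et3N, → 0 °C
Reagents that add atoms: none
Why: Swern oxidation converts both secondary alcohols to a non-enolisable 1,2-diketone without C–C cleavage, removing the C5 and C21 carbinol centres.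

**Step 17**
Reactants: 22 diketone
Product: 23 (5R)-α-hydroxy ketone (C21 ketone, C5 carbinol)
Conditions: ketoreductase ((R)-selective, anti-Prelog, chosen from a screening panel), NADP+ (cat.), i-PrOH, KH2PO4/K2HPO4 buffer pH 7, 10% DMSO, 30 °C
Reagents that add atoms: none
Why: ketoreductase-catalysed asymmetric carbonyl reduction; only the C5 carbonyl is accessible (C21 is flanked by quaternary C19), hydride is delivered anti-Prelog to give the 5R alcohol, and neutral pH avoids epimerisation and α-ketol shift.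

**Step 18**
Reactants: 23 (5R)-α-hydroxy ketone
Product: 24 p-quinone (ring C oxidised; C5–OH and C12 pivalate intact)
Conditions: (NH4)2Ce(NO3)6 (2.5 equiv), MeCN/H2O 2:1, 0 °C, 15 min
Reagents that add atoms: water, O
Why: oxidative demethylation of the 1,4-dimethoxyarene to the quinone is fast at 0 °C and leaves the trisubstituted alkene, the ketol and the ester.

**Step 19**
Reactants: 24 p-quinone
Product: 26 target CNP0156201.1, via enol oxa-Michael adduct 25 (not isolated)
Conditions: Et3N (0.5 equiv), CH2Cl2, −20 → 0 °C; pH 7 buffer quench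
Reagents that add atoms: none
Why: 5-exo oxa-Michael addition of C5–OH to quinone carbon C6 can only occur on the face bearing C21 (this sets C6), and E1cB loss of pivalate from C12 then installs C11=C12 and makes the sequence irreversible (net SN2′).

**Compound list**
1 | 2,5-dimethoxybenzoyl chloride | COc1ccc(OC)c(c1)C(Cl)=O | starting material
2 | N,2,5-trimethoxy-N-methylbenzamide | COc1ccc(OC)c(c1)C(=O)N(C)OC | intermediate
3 | vinylmagnesium bromide | C=C[Mg]Br | starting material
4 | 1-(2,5-dimethoxyphenyl)prop-2-en-1-one | COc1ccc(OC)c(c1)C(=O)C=C | intermediate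
5 | hex-5-en-2-one | CC(=O)CCC=C | starting material
6 | (E)-1-(2,5-dimethoxyphenyl)hept-2-ene-1,6-dione | COc1ccc(OC)c(c1)C(=O)/C=C/CCC(C)=O | intermediate
7 | but-2-yn-1-ol | CC#CCO | starting material
8 | (but-2-yn-1-yloxy)(tert-butyl)dimethylsilane | CC#CCO[Si](C)(C)C(C)(C)C | intermediate
9 | (Z)-tert-butyldimethyl{[3-(4,4,5,5-tetramethyl-1,3,2-dioxaborolan-2-yl)but-2-en-1-yl]oxy}silane | C/C(B1OC(C)(C)C(C)(C)O1)=C\CO[Si](C)(C)C(C)(C)C | intermediate
10 | rhodium Z-enolate of the (14S) 1,4-adduct (BINAP on Rh not drawn) | COc1ccc(OC)c(c1)/C(O[Rh])=C/[C@H](CCC(C)=O)/C(C)=C/CO[Si](C)(C)C(C)(C)C | intermediate (not isolated)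
11 | (13R,14S,17S)-ring A ketol | COc1ccc(OC)c(c1)C(=O)[C@@H]1[C@H](CC[C@]1(C)O)/C(C)=C/CO[Si](C)(C)C(C)(C)C | intermediate
12 | (12S,13S,14S,17S)-1,3-diol | COc1ccc(OC)c(c1)[C@@H](O)[C@@H]1[C@H](CC[C@]1(C)O)/C(C)=C/CO[Si](C)(C)C(C)(C)C | intermediate
13 | C12 pivalate of 12 | COc1ccc(OC)c(c1)[C@@H](OC(=O)C(C)(C)C)[C@@H]1[C@H](CC[C@]1(C)O)/C(C)=C/CO[Si](C)(C)C(C)(C)C | intermediate
14 | (E)-allylic alcohol | COc1ccc(OC)c(c1)[C@@H](OC(=O)C(C)(C)C)[C@@H]1[C@H](CC[C@]1(C)O)/C(C)=C/CO | intermediate
15 | (19R,21R)-epoxy alcohol | COc1ccc(OC)c(c1)[C@@H](OC(=O)C(C)(C)C)[C@@H]1[C@H](CC[C@]1(C)O)[C@@]1(C)O[C@@H]1CO | intermediate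
16 | (19R,21S)-epoxy aldehyde | COc1ccc(OC)c(c1)[C@@H](OC(=O)C(C)(C)C)[C@@H]1[C@H](CC[C@]1(C)O)[C@@]1(C)O[C@@H]1C=O | intermediate
17 | (2-methylprop-1-en-1-yl)magnesium bromide | CC(C)=C[Mg]Br | starting material
18 | epoxy allylic alcohol, C5 epimer mixture | COc1ccc(OC)c(c1)[C@@H](OC(=O)C(C)(C)C)[C@@H]1[C@H](CC[C@]1(C)O)[C@@]1(C)O[C@@H]1C(O)C=C(C)C | intermediate
19 | C5 TBS ether of 18, C5 epimer mixture | COc1ccc(OC)c(c1)[C@@H](OC(=O)C(C)(C)C)[C@@H]1[C@H](CC[C@]1(C)O)[C@@]1(C)O[C@@H]1C(O[Si](C)(C)C(C)(C)C)C=C(C)C | intermediate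
20 | tricyclic C21 alcohol, C5 epimer mixture | COc1ccc(OC)c2c1[C@](C)([C@H](O)C(O[Si](C)(C)C(C)(C)C)C=C(C)C)[C@H]1CC[C@](C)(O)[C@@H]1[C@@H]2OC(=O)C(C)(C)C | intermediate
21 | C5,C21-diol, C5 epimer mixture | COc1ccc(OC)c2c1[C@](C)([C@H](O)C(O)C=C(C)C)[C@H]1CC[C@](C)(O)[C@@H]1[C@@H]2OC(=O)C(C)(C)C | intermediate
22 | (12S,13S,14S,17S,19R)-C5,C21-diketone | COc1ccc(OC)c2c1[C@](C)(C(=O)C(=O)C=C(C)C)[C@H]1CC[C@](C)(O)[C@@H]1[C@@H]2OC(=O)C(C)(C)C | intermediate
23 | (5R,12S,13S,14S,17S,19R)-α-hydroxy ketone | COc1ccc(OC)c2c1[C@](C)(C(=O)[C@H](O)C=C(C)C)[C@H]1CC[C@](C)(O)[C@@H]1[C@@H]2OC(=O)C(C)(C)C | intermediate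
24 | (5R,12S,13S,14S,17S,19R)-p-quinone | O=C1C=CC(=O)C2=C1[C@](C)(C(=O)[C@H](O)C=C(C)C)[C@H]1CC[C@](C)(O)[C@@H]1[C@@H]2OC(=O)C(C)(C)C | intermediate
25 | enol oxa-Michael adduct (5R,6S,12S,13S,14S,17S,19R) | CC(C)=C[C@H]1O[C@@]23C(=O)C=CC(O)=C2[C@@H](OC(=O)C(C)(C)C)[C@@H]2[C@H](CC[C@]2(C)O)[C@@]3(C)C1=O | intermediate (not isolated)
26 | CNP0156201.1 (5R,6S,13R,14S,17S,19R) | CC(C)=C[C@H]1O[C@@]23C(=O)C=CC(=O)C2=C[C@@H]2[C@H](CC[C@]2(C)O)[C@@]3(C)C1=O | target

**Totals**
Total steps: 19. Longest linear sequence: 17 (steps 1–3 and 6–19; steps 4–5 are a side branch).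

**Steps most likely to fail, with fallbacks**

Step 6 is at risk because the hindered, α-methyl alkenylboronate may transmetalate slowly and protodeboronate before adding. The fallback sets out from silyl ether 8 and enedione 6 and changes the organometallic manifold. Hydrozirconation of 8 with Cp2Zr(H)Cl in THF places zirconium on the methyl-bearing carbon and gives the alkenylzirconocene chloride F1. Under anhydrous [Rh(cod)(MeCN)2]BF4/(R)-BINAP catalysis F1 adds to 6, and the resulting zirconium enolate closes the aldol ring. Aqueous NH4Cl work-up returns the route at ketol 11.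

Step 14 is at risk because the allylic silyl ether and the isobutenyl group of 19 may ionise or rearrange under BF3 faster than the arene attacks. The fallback sets out from epoxy alcohol 15 and cyclises before the side chain is built. Silylation (TBSCl, imidazole) gives the primary silyl ether F2, and BF3·OEt2 at −78 °C gives the tricyclic alcohol F3. HF·pyridine then gives the diol F4, and Swern oxidation gives the non-enolisable keto aldehyde F5. Nozaki–Hiyama–Kishi coupling of F5 with 1-bromo-2-methylprop-1-ene (CrCl2, NiCl2 cat., DMF) adds only to the aldehyde and gives 23 together with its C5 epimer F6. Swern oxidation of the pair returns the route at diketone 22.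

Step 17 is at risk because no panel ketoreductase may accept the bulky diketone with the required sense. The fallback sets out from diketone 22 and replaces asymmetric reduction by reduction followed by an enzymatic separation. Zn(BH4)2 in Et2O at −40 °C reduces only the unhindered C5 carbonyl and gives 23 together with its C5 epimer F7. Burkholderia cepacia lipase with vinyl acetate in MTBE acetylates the 5R alcohol (Kazlauskas preference) to the acetate F8. Unreacted F7 is separated and re-oxidised with Dess–Martin periodinane to 22. Candida antarctica lipase B in pH 7 buffer/MeCN hydrolyses F8 and returns the route at 23.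

**Further compounds**
F1 | step 6 | chlorobis(cyclopentadienyl)[(E)-4-(tert-butyldimethylsilyloxy)but-2-en-2-yl]zirconium, Cp2Zr(Cl)[C(CH3)=CHCH2OTBS] | C/C(=C\CO[Si](C)(C)C(C)(C)C)[Zr](Cl)(C1C=CC=C1)C1C=CC=C1
F2 | step 14 | primary TBS ether of epoxy alcohol 15 | COc1ccc(OC)c(c1)[C@@H](OC(=O)C(C)(C)C)[C@@H]1[C@H](CC[C@]1(C)O)[C@@]1(C)O[C@@H]1CO[Si](C)(C)C(C)(C)C
F3 | step 14 | tricyclic C21 alcohol with C5H2–OTBS | COc1ccc(OC)c2c1[C@](C)([C@H](O)CO[Si](C)(C)C(C)(C)C)[C@H]1CC[C@](C)(O)[C@@H]1[C@@H]2OC(=O)C(C)(C)C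
F4 | step 14 | tricyclic C5,C21-diol (C5H2OH) | COc1ccc(OC)c2c1[C@](C)([C@H](O)CO)[C@H]1CC[C@](C)(O)[C@@H]1[C@@H]2OC(=O)C(C)(C)C
F5 | step 14 | tricyclic C21-keto C5-aldehyde | COc1ccc(OC)c2c1[C@](C)(C(=O)C=O)[C@H]1CC[C@](C)(O)[C@@H]1[C@@H]2OC(=O)C(C)(C)C
F6 | step 14 | (5S)-epimer of 23 | COc1ccc(OC)c2c1[C@](C)(C(=O)[C@@H](O)C=C(C)C)[C@H]1CC[C@](C)(O)[C@@H]1[C@@H]2OC(=O)C(C)(C)C
F7 | step 17 | (5S)-epimer of 23 | COc1ccc(OC)c2c1[C@](C)(C(=O)[C@@H](O)C=C(C)C)[C@H]1CC[C@](C)(O)[C@@H]1[C@@H]2OC(=O)C(C)(C)C
F8 | step 17 | (5R)-C5 acetate of 23 | COc1ccc(OC)c2c1[C@](C)(C(=O)[C@H](OC(C)=O)C=C(C)C)[C@H]1CC[C@](C)(O)[C@@H]1[C@@H]2OC(=O)C(C)(C)C
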